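**Assumption:** the target has no stereocentre (it is achiral), so there is no enantiomer to control; it is drawn as the free tris(hydrogen sulfate), so the last step ends with an H⁺ exchange (the tripotassium salt is the storable form).

## Retrosynthetic overview

1. Target 11 ⇒ quercetin 3-acetate 10 by tris-O-sulfation; the chelated 5-OH is spared.
2. 10 ⇒ 3',4'-di-O-benzyl ether 9 by neutral hydrogenolysis.
3. Key disconnection: ring C of 9 (C4–C4a and O1–C2) ⇒ unprotected phloroglucinol 6 + α-acetoxy β-keto ester 5 in a thermal Mentzer-type [3+3] annulation. This replaces the usual chalcone/flavonol oxidation or quercetin protection sequence and brings the 3-OAc in already in place.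
4. 5 ⇒ 3',4'-bis(benzyloxy)acetophenone 1 + diethyl carbonate 2 (Claisen, then one-pot α-bromination/acetate displacement).
5. Ring order: rings A and B are bought; ring C is formed in the key step 3.

## Route

Step 1
Reactants: 1 3',4'-bis(benzyloxy)acetophenone; 2 diethyl carbonate
Product: 3 ethyl 3-[3,4-bis(benzyloxy)phenyl]-3-oxopropanoate
Conditions: NaH (2.5 equiv), 2 (3 equiv), toluene, reflux; then aq. HCl, 0 °C
Reagents that add atoms: none
Why: Crossed Claisen condensation (C-ethoxycarbonylation of the methyl ketone enolate), driven to completion by irreversible deprotonation of the β-keto ester product; benzyl ethers are inert.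

Step 2
Reactants: 3 ethyl 3-[3,4-bis(benzyloxy)phenyl]-3-oxopropanoate
Product: 5 ethyl 2-acetoxy-3-[3,4-bis(benzyloxy)phenyl]-3-oxopropanoate (racemic), via α-bromo β-keto ester 4 (not isolated)
Conditions: NBS (1.05 equiv), NH4OAc (10 mol %), MeCN, 0 °C to rt; then KOAc (2.5 equiv), DMF, rt
Reagents that add atoms: N-bromosuccinimide O=C1CCC(=O)N1Br (its Br ends up in 4 only); potassium acetate CC(=O)[O-].[K+] (the acetoxy group of 5)
Why: Electrophilic α-bromination of the β-keto ester enol followed by SN2 displacement of the doubly activated bromide by acetate; the new α-centre is racemic and is destroyed when ring C aromatises in step 3.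

Step 3
Reactants: 5 ethyl 2-acetoxy-3-[3,4-bis(benzyloxy)phenyl]-3-oxopropanoate; 6 phloroglucinol (anhydrous)
Product: 9 2-[3,4-bis(benzyloxy)phenyl]-5,7-dihydroxy-4-oxo-4H-chromen-3-yl acetate, via acylketene 7 (not isolated), via 2-acetoxy-1,3-diketone 8 (not isolated)
Conditions: 5 (1.0 equiv), 6 (1.1 equiv), neat melt, microwave, 235–240 °C, 5–8 min, N2 sweep
Reagents that add atoms: none
Why: Proposed new method: above 200 °C the β-keto ester 5 loses EtOH to the α-oxoketene 7, which C-acylates the very nucleophilic phloroglucinol (directly or by O-acylation and thermal Fries shift) to diketone 8, whose ortho-OH adds to the aroyl carbonyl and then loses water (C3–H is the only β-hydrogen, so water and not AcOH is eliminated) to give the γ-pyrone; the closest known reaction is the catalyst-free Mentzer chromone synthesis of 5,7-dihydroxyflavones from phloroglucinol and benzoylacetates, and the untested element is survival of the α-acetoxy group, which meets no acid, base or external nucleophile once EtOH and H2O are swept out; no stereocentre remains.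

Step 4
Reactants: 9 2-[3,4-bis(benzyloxy)phenyl]-5,7-dihydroxy-4-oxo-4H-chromen-3-yl acetate
Product: 10 2-(3,4-dihydroxyphenyl)-5,7-dihydroxy-4-oxo-4H-chromen-3-yl acetate (quercetin 3-acetate)
Conditions: H2 (1 atm), 10 % Pd/C, THF–EtOAc, rt
Reagents that add atoms: none
Why: Catalytic hydrogenolysis of the two benzyl aryl ethers under neutral aprotic conditions, which neither solvolyse the 3-acetate nor reduce the tetrasubstituted C2=C3 bond of the vinylogous ester.

Step 5
Reactants: 10 quercetin 3-acetate
Product: 11 target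
Conditions: SO3·pyridine (12 equiv), dry DMF–pyridine 4:1, 40 °C; then cold H2O, Dowex 50W (H+), 0 °C, LH-20, lyophilise
Reagents that add atoms: sulfur trioxide–pyridine complex O=S(=O)([O-])[n+]1ccccc1
Why: Phenol O-sulfonation with an amine–SO3 complex sulfates the 7-, 3'- and 4'-OH groups, while the 5-OH, locked in a hydrogen bond to the C4 carbonyl, is not sulfated under these mild conditions, and the absence of hydroxide or alkoxide keeps the 3-acetate intact.

## Compound list

1 | 3',4'-bis(benzyloxy)acetophenone | CC(=O)c1ccc(OCc2ccccc2)c(OCc2ccccc2)c1 | starting material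
2 | diethyl carbonate | CCOC(=O)OCC | starting material
3 | ethyl 3-[3,4-bis(benzyloxy)phenyl]-3-oxopropanoate | CCOC(=O)CC(=O)c1ccc(OCc2ccccc2)c(OCc2ccccc2)c1 | intermediate
4 | ethyl 2-bromo-3-[3,4-bis(benzyloxy)phenyl]-3-oxopropanoate (racemic, not isolated) | CCOC(=O)C(Br)C(=O)c1ccc(OCc2ccccc2)c(OCc2ccccc2)c1 | intermediate
5 | ethyl 2-acetoxy-3-[3,4-bis(benzyloxy)phenyl]-3-oxopropanoate (racemic) | CCOC(=O)C(OC(C)=O)C(=O)c1ccc(OCc2ccccc2)c(OCc2ccccc2)c1 | intermediate
6 | phloroglucinol (benzene-1,3,5-triol) | Oc1cc(O)cc(O)c1 | starting material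
7 | 1-[3,4-bis(benzyloxy)benzoyl]-2-oxoethenyl acetate (acylketene, not isolated) | CC(=O)OC(=C=O)C(=O)c1ccc(OCc2ccccc2)c(OCc2ccccc2)c1 | intermediate
8 | 1-[3,4-bis(benzyloxy)phenyl]-1,3-dioxo-3-(2,4,6-trihydroxyphenyl)propan-2-yl acetate (racemic, enolisable, not isolated) | CC(=O)OC(C(=O)c1ccc(OCc2ccccc2)c(OCc2ccccc2)c1)C(=O)c1c(O)cc(O)cc1O | intermediate
9 | 2-[3,4-bis(benzyloxy)phenyl]-5,7-dihydroxy-4-oxo-4H-chromen-3-yl acetate (3-O-acetyl-3',4'-di-O-benzylquercetin) | CC(=O)Oc1c(-c2ccc(OCc3ccccc3)c(OCc3ccccc3)c2)oc2cc(O)cc(O)c2c1=O | intermediate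
10 | 2-(3,4-dihydroxyphenyl)-5,7-dihydroxy-4-oxo-4H-chromen-3-yl acetate (quercetin 3-acetate) | CC(=O)Oc1c(-c2ccc(O)c(O)c2)oc2cc(O)cc(O)c2c1=O | intermediate
11 | target | CC(=O)Oc1c(-c2ccc(OS(=O)(=O)O)c(OS(=O)(=O)O)c2)oc2cc(OS(=O)(=O)O)cc(O)c2c1=O | target

## Step count and risk

Total step count: 5 (step 2 is a one-pot, two-stage operation). Longest linear sequence: 5 steps, from 1.

The three steps most likely to fail, in order of risk:

**Step 3 (thermal annulation with the acetate in place).** The risks are acetyl transfer to phenols or loss of the acetate at 240 °C. The fallback sets out from 3 (with 6) and comes back at 10; it forms the flavone without the acetate and oxidises C3 late. Compound 3 and 6 are condensed under the same thermal conditions, which is the precedented acetoxy-free Mentzer reaction, to give 3',4'-bis(benzyloxy)-5,7-dihydroxyflavone F1. Exhaustive benzylation (BnBr, K2CO3, DMF, 80 °C) gives 5,7,3',4'-tetrakis(benzyloxy)flavone F2. Epoxidation of the C2=C3 bond with dimethyldioxirane (acetone–CH2Cl2, 0 °C), followed by acid-catalysed epoxide opening (cat. TsOH), gives 3-hydroxy-5,7,3',4'-tetrakis(benzyloxy)flavone F3. Acetylation (Ac2O, pyridine) gives 3-acetoxy-5,7,3',4'-tetrakis(benzyloxy)flavone F4, and hydrogenolysis (H2, Pd/C, THF–EtOAc) gives 10.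

**Step 5 (direct tris-sulfation).** The risks are incomplete sulfation of the 3',4'-catechol, acetate loss or migration, and the handling of a polyanionic product. The fallback sets out from 10 and comes back at 11; it uses masked sulfates that can be purified on silica. Compound 10 is treated with 2,2,2-trichloroethyl chlorosulfate (3.3 equiv), Et3N and catalytic DMAP in THF at 0 °C; the chelated 5-OH is left free. This gives 3-acetoxy-5-hydroxyflavone-7,3',4'-triyl tris(2,2,2-trichloroethyl sulfate) F5. Reductive removal of the trichloroethyl groups (Zn dust, HCO2NH4, MeCN–THF, rt), then H⁺ exchange, gives 11.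

**Step 2 (bromination/displacement).** The risks are dibromination, or reduction and dimerisation of the bromide instead of substitution. The fallback sets out from 3 and comes back at 5; it replaces the SN2 step by a carbenoid O–H insertion. Diazo transfer to 3 (4-acetamidobenzenesulfonyl azide, Et3N, MeCN) gives ethyl 2-diazo-3-[3,4-bis(benzyloxy)phenyl]-3-oxopropanoate F6. Rh2(OAc)4-catalysed O–H insertion into acetic acid (AcOH, CH2Cl2, 40 °C) gives 5.

## Further compounds

F1 | step 3 | 3',4'-bis(benzyloxy)-5,7-dihydroxyflavone | O=c1cc(-c2ccc(OCc3ccccc3)c(OCc3ccccc3)c2)oc2cc(O)cc(O)c12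
F2 | step 3 | 5,7,3',4'-tetrakis(benzyloxy)flavone | O=c1cc(-c2ccc(OCc3ccccc3)c(OCc3ccccc3)c2)oc2cc(OCc3ccccc3)cc(OCc3ccccc3)c12
F3 | step 3 | 3-hydroxy-5,7,3',4'-tetrakis(benzyloxy)flavone | O=c1c(O)c(-c2ccc(OCc3ccccc3)c(OCc3ccccc3)c2)oc2cc(OCc3ccccc3)cc(OCc3ccccc3)c12
F4 | step 3 | 3-acetoxy-5,7,3',4'-tetrakis(benzyloxy)flavone | CC(=O)Oc1c(-c2ccc(OCc3ccccc3)c(OCc3ccccc3)c2)oc2cc(OCc3ccccc3)cc(OCc3ccccc3)c2c1=O
F5 | step 5 | 3-acetoxy-5-hydroxyflavone-7,3',4'-triyl tris(2,2,2-trichloroethyl sulfate) | CC(=O)Oc1c(-c2ccc(OS(=O)(=O)OCC(Cl)(Cl)Cl)c(OS(=O)(=O)OCC(Cl)(Cl)Cl)c2)oc2cc(OS(=O)(=O)OCC(Cl)(Cl)Cl)cc(O)c2c1=O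
F6 | step 2 | ethyl 2-diazo-3-[3,4-bis(benzyloxy)phenyl]-3-oxopropanoate | CCOC(=O)C(=[N+]=[N-])C(=O)c1ccc(OCc2ccccc2)c(OCc2ccccc2)c1
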